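The decalin is cut at its ring-fusion bond C5–C10, the only bond shared by rings A and B. Because C5 is α to the C6 oxygen and the methyl-bearing C10 is allylic to C8=C9, both rings can be drawn from one ten-membered ring: a (3Z,5E)-cyclodeca-3,5-dienone made by alkynyl oxy-Cope ring expansion of a cyclohexanol. In a single operation a confined chiral Brønsted acid protonates C1, the C6 enol closes onto the C10 allyl cation, and rings A and B, the C5–C10 bond and the C5/C10 stereocentres appear together. Hydride delivery to C6, acetylation and a Negishi coupling with 4-bromofuran-2(5H)-one complete the target.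

Key step: step 6

Remark: atoms carry labdane numbers throughout (ring A = C1–C5 and C10, ring B = C5–C10, C11–C12 chain, butenolide C13–C16); 7 and 9 are racemic and their stereocentres vanish in step 5, so absolute configuration enters only in step 6, and the C6 ketone is carried unprotected into that step because its enol is the nucleophile.

Step 1
Reactants: 1 pent-3-yn-1-ol
Product: 2 triisopropyl(pent-3-yn-1-yloxy)silane
Conditions: TIPSCl, imidazole, DMF, 0 → 25 °C
Reagents that add atoms: chlorotriisopropylsilane, CC(C)[Si](Cl)(C(C)C)C(C)C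
Why: Imidazole-promoted O-silylation of a primary alcohol is routine, and the TIPS ether should survive the amide base, KH, the strong acid of step 6 and LiAlH4 while its bulk keeps the ether oxygen away from the cation.

Step 2
Reactants: 2 triisopropyl(pent-3-yn-1-yloxy)silane
Product: 4 (E)-(4-bromopent-3-en-1-yloxy)triisopropylsilane, via alkenyl-ZrCp2Cl 3 (not isolated)
Conditions: Cp2Zr(H)Cl (1.5 equiv), THF, 50 °C; then NBS, 0 °C
Reagents that add atoms: N-bromosuccinimide, O=C1CCC(=O)N1Br
Why: Hydrozirconation adds Zr–H syn across the alkyne and, on equilibration with excess reagent, should place zirconium on the less hindered methyl-bearing carbon; bromodezirconation proceeds with retention to the (E)-bromide.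

Step 3
Reactants: 5 3,3-dimethylcyclohexanone, 4 (E)-(4-bromopent-3-en-1-yloxy)triisopropylsilane
Product: 7 rac-5,5-dimethyl-2-[(E)-5-(triisopropylsilyloxy)pent-2-en-2-yl]cyclohexan-1-one, via lithium 5,5-dimethylcyclohexenolate 6 (not isolated)
Conditions: 5 (2 equiv), LiN(SiMe3)2, THF, −78 → 0 °C; then 4, Pd2(dba)3 (cat.), P(t-Bu)3·HBF4 (cat.), PhMe, 25 → 50 °C; aq. NH4Cl
Reagents that add atoms: none
Why: In this palladium-catalysed α-alkenylation of a ketone enolate, kinetic deprotonation should occur at C6, away from the neopentyl C2, the coupling retains the alkene geometry, and the product rests as its dienolate until α-protonation on work-up gives the β,γ-unsaturated ketone, whose new stereocentre is racemic and is erased in step 5.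

Step 4
Reactants: 7 rac-5,5-dimethyl-2-[(E)-5-(triisopropylsilyloxy)pent-2-en-2-yl]cyclohexan-1-one, 8 prop-1-yn-1-ylmagnesium bromide
Product: 9 rac-(1R,2R)-5,5-dimethyl-1-(prop-1-yn-1-yl)-2-[(E)-5-(triisopropylsilyloxy)pent-2-en-2-yl]cyclohexan-1-ol
Conditions: 8, CeCl3 (anhydrous), THF, −78 °C; aq. NH4Cl
Reagents that add atoms: none
Why: Cerium-mediated Grignard 1,2-addition suppresses enolisation of the acidic allylic α-hydrogen, and the axial C5 methyl blocks the axial trajectory, so the alkynyl group should enter equatorially, trans to the equatorial alkenyl group, which is the arrangement the oxy-Cope needs.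

Step 5
Reactants: 9 rac-(1R,2R)-5,5-dimethyl-1-(prop-1-yn-1-yl)-2-[(E)-5-(triisopropylsilyloxy)pent-2-en-2-yl]cyclohexan-1-ol
Product: 14 (3Z,5E)-3,5,9,9-tetramethyl-4-[2-(triisopropylsilyloxy)ethyl]cyclodeca-3,5-dien-1-one, via potassium alkoxide 10 (not isolated), via potassium allenolate 11 (not isolated), via cyclodeca-2,5-dienone 12 (not isolated), via potassium trienolate 13 (not isolated)
Conditions: KH, 18-crown-6, THF, 0 → 25 °C; t-BuOH, 0 °C; then poured into AcOH/THF, −78 °C
Reagents that add atoms: none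
Why: In this anionic alkynyl oxy-Cope rearrangement the crown-separated alkoxide should undergo the [3,3] shift through a chair-like array whose diequatorial substituents become the (E)-C10=C1 alkene, the allenolate is relayed by the t-BuOH/KOt-Bu proton shuttle to the more delocalised trienolate, and kinetic protonation at the α-carbon C7 (deconjugative protonation) leaves the ring-cis tetrasubstituted C8=C9 bond and no stereocentre.

Step 6
Reactants: 14 (3Z,5E)-3,5,9,9-tetramethyl-4-[2-(triisopropylsilyloxy)ethyl]cyclodeca-3,5-dien-1-one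
Product: 15 (4aS,8aS)-3,4a,8,8-tetramethyl-4-[2-(triisopropylsilyloxy)ethyl]-4a,5,6,7,8,8a-hexahydronaphthalen-1(2H)-one
Conditions: confined imidodiphosphorimidate acid (IDPi from 3,3′-diaryl-BINOL, N-triflyl core; the antipode that delivers 10S), 5 mol %, PhMe/cyclohexane, −40 → 0 °C
Reagents that add atoms: none
Why: Proposed new method: the confined acid should protonate C1 of the twisted C8=C9–C10=C1 diene to a tertiary allyl cation held against the chiral anion, and the C5=C6 enol, which the same acid forms reversibly, should attack C10 across the ring and collapse to the ketone, so that the C5–C10 bond and the β,γ-unsaturated C6 ketone arise directly. The closest known reaction types are the acid-induced transannular cyclisation of (E)-cyclodecadienes (germacrane to eudesmane), the Conia-ene addition of a ketone enol to an alkene and chiral-acid-catalysed cation–olefin cyclisation; none has joined an enol to a diene across a medium ring under catalyst control. Ring B (C5 to C10) closes 6-endo at the allyl terminus C10 and ring A (C10, C1 to C5) closes through the same bond as a six-membered chair, so one σ-bond completes both rings. C10 is set by the catalyst, which must select one of the two rapidly interconverting enantiomeric crown conformers of the planar-chiral (E)-cyclodecadienone and with it the face of the cation; C5 follows from the chair–chair arrangement open to the (E)-C10=C1 alkene and, being α to the ketone, can also relax to the more stable trans fusion. The step needs C-protonation at C1 and closure from C5 to C10 in preference to attack at C8, to enolisation towards C7 and to a carbonyl-ene closure between C1 and C6: attack at C8 would give a four-membered ring, the C7 dienol is unproductive and returns by ketonisation, the doubly substituted diene is far more basic than an isolated alkene, and in the conformer that aligns C5 with C10 the atoms C1 and C6 lie anti about the forming bond and cannot meet.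

Step 7
Reactants: 15 (4aS,8aS)-3,4a,8,8-tetramethyl-4-[2-(triisopropylsilyloxy)ethyl]-4a,5,6,7,8,8a-hexahydronaphthalen-1(2H)-one
Product: 16 (1R,4aS,8aS)-3,4a,8,8-tetramethyl-4-[2-(triisopropylsilyloxy)ethyl]-1,2,4a,5,6,7,8,8a-octahydronaphthalen-1-ol
Conditions: LiAlH4, Et2O, −78 → −20 °C; H2O
Reagents that add atoms: none
Why: In this metal hydride 1,2-reduction the β-face of C6 is screened by the syn-axial methyls on C10 and C4, so hydride should arrive from the α-face and give the axial 6β-alcohol (C6 R).

Step 8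
Reactants: 16 (1R,4aS,8aS)-3,4a,8,8-tetramethyl-4-[2-(triisopropylsilyloxy)ethyl]-1,2,4a,5,6,7,8,8a-octahydronaphthalen-1-ol
Product: 17 (1R,4aS,8aS)-3,4a,8,8-tetramethyl-4-[2-(triisopropylsilyloxy)ethyl]-1,2,4a,5,6,7,8,8a-octahydronaphthalen-1-yl acetate
Conditions: Ac2O, DMAP, pyridine, 40 °C
Reagents that add atoms: acetic anhydride, CC(=O)OC(C)=O
Why: DMAP-catalysed acylation through the N-acetylpyridinium ion should esterify even this hindered axial alcohol on gentle warming, with retention at C6 because the C–O bond is untouched.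

Step 9
Reactants: 17 (1R,4aS,8aS)-3,4a,8,8-tetramethyl-4-[2-(triisopropylsilyloxy)ethyl]-1,2,4a,5,6,7,8,8a-octahydronaphthalen-1-yl acetate
Product: 18 (1R,4aS,8aS)-4-(2-hydroxyethyl)-3,4a,8,8-tetramethyl-1,2,4a,5,6,7,8,8a-octahydronaphthalen-1-yl acetate
Conditions: Bu4NF, AcOH, THF, 0 → 25 °C
Reagents that add atoms: none
Why: Fluoride-mediated desilylation cleaves the primary TIPS ether, and the acetic acid buffer should keep the hindered 6β-acetate from hydrolysis or migration.

Step 10
Reactants: 18 (1R,4aS,8aS)-4-(2-hydroxyethyl)-3,4a,8,8-tetramethyl-1,2,4a,5,6,7,8,8a-octahydronaphthalen-1-yl acetate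
Product: 19 (1R,4aS,8aS)-4-(2-iodoethyl)-3,4a,8,8-tetramethyl-1,2,4a,5,6,7,8,8a-octahydronaphthalen-1-yl acetate
Conditions: PPh3, I2, imidazole, CH2Cl2, 0 °C
Reagents that add atoms: iodine, II
Why: The Appel reaction turns the unhindered primary alcohol into the iodide by SN2 displacement of the alkoxyphosphonium ion, under conditions that leave the acetate and the tetrasubstituted alkene alone.

Step 11
Reactants: 19 (1R,4aS,8aS)-4-(2-iodoethyl)-3,4a,8,8-tetramethyl-1,2,4a,5,6,7,8,8a-octahydronaphthalen-1-yl acetate, 20 4-bromofuran-2(5H)-one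
Product: 22 (1R,4aS,8aS)-3,4a,8,8-tetramethyl-4-[2-(5-oxo-2,5-dihydrofuran-3-yl)ethyl]-1,2,4a,5,6,7,8,8a-octahydronaphthalen-1-yl acetate, via alkylzinc iodide 21 (not isolated)
Conditions: Zn dust, LiCl, THF, 40 °C; then 20, Pd(PPh3)4 (5 mol %), THF, 25 → 50 °C
Reagents that add atoms: none
Why: Zinc insertion into the primary iodide tolerates the ester, and Negishi coupling of the alkylzinc with the β-bromobutenolide (oxidative addition to zerovalent palladium, transmetalation, reductive elimination) should attach C12 to C13 without touching any stereocentre.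

Compound list
1 | pent-3-yn-1-ol | CC#CCCO | starting material
2 | triisopropyl(pent-3-yn-1-yloxy)silane | CC#CCCO[Si](C(C)C)(C(C)C)C(C)C | intermediate
3 | chlorido[(E)-5-(triisopropylsilyloxy)pent-2-en-2-yl]bis(cyclopentadienyl)zirconium (alkenyl-ZrCp2Cl) | Cl[Zr](C1C=CC=C1)(C1C=CC=C1)/C(C)=C/CCO[Si](C(C)C)(C(C)C)C(C)C | intermediate (not isolated)
4 | (E)-(4-bromopent-3-en-1-yloxy)triisopropylsilane | Br/C(C)=C/CCO[Si](C(C)C)(C(C)C)C(C)C | intermediate
5 | 3,3-dimethylcyclohexanone | CC1(C)CCCC(=O)C1 | starting material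
6 | lithium 5,5-dimethylcyclohex-1-en-1-olate | [Li+].[O-]C1=CCCC(C)(C)C1 | intermediate (not isolated)
7 | rac-5,5-dimethyl-2-[(E)-5-(triisopropylsilyloxy)pent-2-en-2-yl]cyclohexan-1-one | O=C1CC(C)(C)CCC1/C(C)=C/CCO[Si](C(C)C)(C(C)C)C(C)C | intermediate
8 | prop-1-yn-1-ylmagnesium bromide | CC#C[Mg]Br | starting material
9 | rac-(1R,2R)-5,5-dimethyl-1-(prop-1-yn-1-yl)-2-[(E)-5-(triisopropylsilyloxy)pent-2-en-2-yl]cyclohexan-1-ol (propynyl trans to alkenyl, hydroxyl cis to it; one enantiomer drawn) | CC#C[C@]1(O)CC(C)(C)CC[C@H]1/C(C)=C/CCO[Si](C(C)C)(C(C)C)C(C)C | intermediate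
10 | potassium alkoxide of 9 (racemic; one enantiomer drawn) | CC#C[C@]1([O-])CC(C)(C)CC[C@H]1/C(C)=C/CCO[Si](C(C)C)(C(C)C)C(C)C.[K+] | intermediate (not isolated)
11 | potassium (5E)-3,5,9,9-tetramethyl-4-[2-(triisopropylsilyloxy)ethyl]cyclodeca-1,2,5-trien-1-olate | [K+].[O-]C1=C=C(C)C(CCO[Si](C(C)C)(C(C)C)C(C)C)/C(C)=C/CCC(C)(C)C1 | intermediate (not isolated)
12 | (5E)-3,5,9,9-tetramethyl-4-[2-(triisopropylsilyloxy)ethyl]cyclodeca-2,5-dien-1-one (C2=C3 geometry and C4 configuration not fixed) | O=C1C=C(C)C(CCO[Si](C(C)C)(C(C)C)C(C)C)/C(C)=C/CCC(C)(C)C1 | intermediate (not isolated)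
13 | potassium (3Z,5E)-3,5,9,9-tetramethyl-4-[2-(triisopropylsilyloxy)ethyl]cyclodeca-1,3,5-trien-1-olate | [K+].[O-]C1=C/C(C)=C(CCO[Si](C(C)C)(C(C)C)C(C)C)\C(C)=C\CCC(C)(C)C1 | intermediate (not isolated)
14 | (3Z,5E)-3,5,9,9-tetramethyl-4-[2-(triisopropylsilyloxy)ethyl]cyclodeca-3,5-dien-1-one | O=C1C/C(C)=C(CCO[Si](C(C)C)(C(C)C)C(C)C)\C(C)=C\CCC(C)(C)C1 | intermediate
15 | (4aS,8aS)-3,4a,8,8-tetramethyl-4-[2-(triisopropylsilyloxy)ethyl]-4a,5,6,7,8,8a-hexahydronaphthalen-1(2H)-one (5S,10S; trans-fused 8-en-6-one) | O=C1CC(C)=C(CCO[Si](C(C)C)(C(C)C)C(C)C)[C@@]2(C)CCCC(C)(C)[C@H]12 | intermediate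
16 | (1R,4aS,8aS)-3,4a,8,8-tetramethyl-4-[2-(triisopropylsilyloxy)ethyl]-1,2,4a,5,6,7,8,8a-octahydronaphthalen-1-ol (6β-alcohol) | O[C@@H]1CC(C)=C(CCO[Si](C(C)C)(C(C)C)C(C)C)[C@@]2(C)CCCC(C)(C)[C@H]12 | intermediate
17 | (1R,4aS,8aS)-3,4a,8,8-tetramethyl-4-[2-(triisopropylsilyloxy)ethyl]-1,2,4a,5,6,7,8,8a-octahydronaphthalen-1-yl acetate | CC(=O)O[C@@H]1CC(C)=C(CCO[Si](C(C)C)(C(C)C)C(C)C)[C@@]2(C)CCCC(C)(C)[C@H]12 | intermediate
18 | (1R,4aS,8aS)-4-(2-hydroxyethyl)-3,4a,8,8-tetramethyl-1,2,4a,5,6,7,8,8a-octahydronaphthalen-1-yl acetate | CC(=O)O[C@@H]1CC(C)=C(CCO)[C@@]2(C)CCCC(C)(C)[C@H]12 | intermediate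
19 | (1R,4aS,8aS)-4-(2-iodoethyl)-3,4a,8,8-tetramethyl-1,2,4a,5,6,7,8,8a-octahydronaphthalen-1-yl acetate | CC(=O)O[C@@H]1CC(C)=C(CCI)[C@@]2(C)CCCC(C)(C)[C@H]12 | intermediate
20 | 4-bromofuran-2(5H)-one | O=C1C=C(Br)CO1 | starting material
21 | {2-[(4R,4aS,8aS)-4-acetoxy-2,5,5,8a-tetramethyl-3,4,4a,5,6,7,8,8a-octahydronaphthalen-1-yl]ethyl}zinc iodide (same stereocentres as 19) | CC(=O)O[C@@H]1CC(C)=C(CC[Zn]I)[C@@]2(C)CCCC(C)(C)[C@H]12 | intermediate (not isolated)
22 | (1R,4aS,8aS)-3,4a,8,8-tetramethyl-4-[2-(5-oxo-2,5-dihydrofuran-3-yl)ethyl]-1,2,4a,5,6,7,8,8a-octahydronaphthalen-1-yl acetate (6β-acetoxylabda-8,13-dien-15,16-olide; 5S,6R,10S) | CC(=O)O[C@@H]1CC(C)=C(CCC2=CC(=O)OC2)[C@@]2(C)CCCC(C)(C)[C@H]12 | target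

Total step count: 11. Longest linear sequence: 11 steps (1 → 22); ketone 5, Grignard reagent 8 and bromobutenolide 20 enter at steps 3, 4 and 11.

Steps most likely to fail

1. Step 6. The acid may activate the carbonyl rather than the diene, so that C1 bonds to C6 in a transannular carbonyl-ene closure, or the ion pair may close without discriminating between the two crown enantiomers, which would leave C10 uncontrolled. Drift of the product alkene into conjugation is a lesser risk, since repeating the deconjugative protonation returns 15. The fallback is a chiral-pool relay by known reactions that gives up the ten-membered ring. It uses none of compounds 1–14: it sets out from purchased (+)-sclareolide F1, which already holds C5, C10 and the C11–C12 chain in the required configuration, and it comes back at ketone 15. Reduction of F1 with LiAlH4 should give the 8α,12-diol F2, and silylation of the primary hydroxyl (TIPSCl, imidazole) the silyl ether F3. Dehydration of the tertiary alcohol (SOCl2, pyridine) and acid equilibration of the alkenes (p-TsOH, PhH) should give the trisubstituted 7-ene F4, to be separated from its 8(9)-isomer. Allylic oxidation at C6 (CrO3·3,5-dimethylpyrazole, CH2Cl2) should give the 7-en-6-one F5. Deconjugative protonation (KOt-Bu, t-BuOH, then cold AcOH) removes the C9 hydrogen, erases that centre and should give 15.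

2. Step 5. The [3,3] shift may deliver some (Z)-C10=C1 alkene, or the relay from allenolate to trienolate may be incomplete, with loss of control over the position of the double bonds. The fallback sets out from ketone 7 and comes back at dienone 12; it carries the C7=C8 unsaturation in after the ring expansion instead of through an alkyne. Addition of 1-propenylmagnesium bromide with CeCl3 should give the dialkenyl carbinol F6. The classical anionic oxy-Cope rearrangement (KH, 18-crown-6, THF) of this 1,2-dialkenylcyclohexanol should give the regiodefined potassium enolate F7 of the (E)-cyclodec-5-enone. Selenenylation in the same flask (PhSeBr, −78 °C) should give the α-phenylselenyl ketone F8, and oxidation (H2O2, pyridine) the selenoxide F9, whose syn-elimination towards C8 gives 12. Compound 12 is then taken as a separate operation through KOt-Bu/t-BuOH and the cold AcOH quench, via 13, to 14.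

3. Step 3. Base may move the new alkene into conjugation with the ketone, a second alkenylation may occur, or reductive elimination from the congested 1,1-disubstituted alkenylpalladium may be slow. The fallback sets out from ketone 5 and the alkenylzirconium species 3 and comes back at ketone 7; it couples at an sp2 carbon and sets the α-centre afterwards. Dehydrogenation of 5 (IBX, DMSO, 70 °C) should give the enone F10, and iodination (I2, pyridine, CH2Cl2) the α-iodoenone F11. Transmetalation of 3 with ZnCl2 should give the alkenylzinc chloride F12, and Negishi coupling of F12 with F11 (Pd(PPh3)4, THF) the cross-conjugated dienone F13. Conjugate reduction of the ring enone (LiBH(s-Bu)3, THF, −78 °C, protic quench) should return 7.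

Further compounds
F1 | step 6 | (+)-sclareolide | C1C[C@@]3(C)OC(=O)C[C@@H]3[C@@]2(C)CCCC(C)(C)[C@H]12
F2 | step 6 | (1R,2R,4aS,8aS)-1-(2-hydroxyethyl)-2,5,5,8a-tetramethyldecahydronaphthalen-2-ol (13,14,15,16-tetranorlabdane-8α,12-diol) | C1C[C@@](C)(O)[C@H](CCO)[C@@]2(C)CCCC(C)(C)[C@H]12
F3 | step 6 | 12-(triisopropylsilyloxy)-13,14,15,16-tetranorlabdan-8α-ol | C1C[C@@](C)(O)[C@H](CCO[Si](C(C)C)(C(C)C)C(C)C)[C@@]2(C)CCCC(C)(C)[C@H]12
F4 | step 6 | 12-(triisopropylsilyloxy)-13,14,15,16-tetranorlabd-7-ene (5S,9S,10S) | C1C=C(C)[C@H](CCO[Si](C(C)C)(C(C)C)C(C)C)[C@@]2(C)CCCC(C)(C)[C@H]12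
F5 | step 6 | 12-(triisopropylsilyloxy)-13,14,15,16-tetranorlabd-7-en-6-one (9α-H) | O=C1C=C(C)[C@H](CCO[Si](C(C)C)(C(C)C)C(C)C)[C@@]2(C)CCCC(C)(C)[C@H]12
F6 | step 5 | rac-5,5-dimethyl-1-(prop-1-en-1-yl)-2-[(E)-5-(triisopropylsilyloxy)pent-2-en-2-yl]cyclohexan-1-ol (propenyl trans to the pentenyl group; propenyl geometry not fixed) | CC=C[C@]1(O)CC(C)(C)CC[C@H]1/C(C)=C/CCO[Si](C(C)C)(C(C)C)C(C)C
F7 | step 5 | potassium (5E)-3,5,9,9-tetramethyl-4-[2-(triisopropylsilyloxy)ethyl]cyclodeca-1,5-dien-1-olate | [K+].[O-]C1=CC(C)C(CCO[Si](C(C)C)(C(C)C)C(C)C)/C(C)=C/CCC(C)(C)C1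
F8 | step 5 | (5E)-3,5,9,9-tetramethyl-2-(phenylselanyl)-4-[2-(triisopropylsilyloxy)ethyl]cyclodec-5-en-1-one | O=C1C([Se]c2ccccc2)C(C)C(CCO[Si](C(C)C)(C(C)C)C(C)C)/C(C)=C/CCC(C)(C)C1
F9 | step 5 | (5E)-3,5,9,9-tetramethyl-2-(phenylseleninyl)-4-[2-(triisopropylsilyloxy)ethyl]cyclodec-5-en-1-one | O=C1C([Se](=O)c2ccccc2)C(C)C(CCO[Si](C(C)C)(C(C)C)C(C)C)/C(C)=C/CCC(C)(C)C1
F10 | step 3 | 5,5-dimethylcyclohex-2-en-1-one | O=C1C=CCC(C)(C)C1
F11 | step 3 | 2-iodo-5,5-dimethylcyclohex-2-en-1-one | O=C1C(I)=CCC(C)(C)C1
F12 | step 3 | chlorido[(E)-5-(triisopropylsilyloxy)pent-2-en-2-yl]zinc | Cl[Zn]/C(C)=C/CCO[Si](C(C)C)(C(C)C)C(C)C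
F13 | step 3 | 5,5-dimethyl-2-[(E)-5-(triisopropylsilyloxy)pent-2-en-2-yl]cyclohex-2-en-1-one | O=C1C(/C(C)=C/CCO[Si](C(C)C)(C(C)C)C(C)C)=CCC(C)(C)C1
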